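The four-membered ring of the target carries the two aryl groups on C4 and C4′ and the two lactone carbonyl carbons on C3 and C3′ in strict alternation (coumarin numbering), which is the substitution pattern of a 1,3-diaryl squaraine. The cyclobutane is therefore bought as squaric acid, and one two-fold condensation with resorcinol forms both aryl–ring bonds (C4a–C4 and C4a′–C4′); the precursors are simply squaric acid and two resorcinols. Afterwards each ring oxygen is exchanged for a carboxyl carbon by enol triflate carbonylation, two face-selective hydrogenations give the all-cis hydrogens, the ortho hydroxyls close the lactones, the para hydroxyls carry the angular pyrans, and the racemate is resolved last.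

Key step: step 1

Remark on the chemistry: opening both lactones of the target gives an achiral all-cis diacid, so the handedness lies only in which phenol closes onto which carboxyl. Every intermediate before lactonisation is therefore racemic or meso, and an early enantioselective reduction would act on a racemate with a fixed stereocentre. The single enantiomer is secured by resolution in the last step, with its absolute configuration to be assigned by ECD or X-ray analysis. Racemates are drawn as one enantiomer; Ar denotes 2,4-bis(methoxymethoxy)phenyl (MOM-protected resorcinol ring).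

Step 1
Reactants: 1 squaric acid; 2 resorcinol (2 equiv)
Product: 4 1,3-bis(2,4-dihydroxyphenyl)squaraine (neutral quinoid form), via semisquaric acid 3 (not isolated)
Conditions: n-BuOH/toluene (1:1), reflux, azeotropic removal of water (water separator)
Reagents that add atoms: none
Why: Acid-catalysed Friedel–Crafts hydroxyalkylation: C4 of resorcinol (para to one hydroxyl, ortho to the other) adds to a carbonyl carbon of squaric acid (or of its butyl half-ester formed in the medium) and loss of water gives semisquaric acid 3. In 3 the aryl-bearing carbon and its two neighbours form a vinylogous acid, which leaves the diagonal ketone carbon as the only electrophile, so the second resorcinol adds there and a second dehydration gives the 1,3-diaryl dye; this is the condensation by which squaraine dyes are made from squaric acid and electron-rich arenes. No ring is closed, because the four-membered ring is purchased, and the two skeletal bonds C4a–C4 and C4a′–C4′ are formed. No stereocentre is created. The step needs 1,3- over 1,2-diarylation, secured by using the free acid under dehydrating conditions and not a squaric ester or chloride, and attack through resorcinol C4 and not C2, secured by the hindrance of C2 between two hydroxyls. The ortho hydroxyls, hydrogen-bonded to the ring oxygens in 4, are the later lactone oxygens and the para hydroxyls the later pyran oxygens.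

Step 2
Reactants: 4 1,3-bis(2,4-dihydroxyphenyl)squaraine
Product: 5 2,4-bis(2,4-dihydroxyphenyl)-3-hydroxycyclobut-2-en-1-one
Conditions: H2 (1 atm), Pd/C (5 mol %), DMF, rt, stopped when the dye colour is discharged; filtered and kept under argon, used crude
Reagents that add atoms: none
Why: Hydrogenation of the para-quinone methide unit of the dye (formal 1,6-addition of H2) should put one hydrogen on the ring carbon and restore both arenes, leaving the vinylogous acid 5, whose fully substituted enolised 1,3-diketone C=C resists further hydrogenation; the new sp3 centre is stereolabile through keto–enol tautomerism.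

Step 3
Reactants: 5 2,4-bis(2,4-dihydroxyphenyl)-3-hydroxycyclobut-2-en-1-one
Product: 7 2,4-di-Ar-3-hydroxycyclobut-2-en-1-one, via pentakis(methoxymethyl) compound 6 (not isolated)
Conditions: MOMCl (7 equiv), i-Pr2NEt (8 equiv), CH2Cl2/DMF, 0 °C → rt; then 0.5 M aq. HCl, THF, 0 °C
Reagents that add atoms: chloromethyl methyl ether (MOMCl), COCCl
Why: Williamson-type O-alkylation of the four phenols and the enol oxygen by the hard electrophile MOMCl, then selective acid hydrolysis of the vinylogous MOM ester, whose leaving group (a vinylogous carboxylate) makes it far more labile than the aryl MOM ethers.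

Step 4
Reactants: 7 2,4-di-Ar-3-hydroxycyclobut-2-en-1-one
Product: 8 2,4-di-Ar-3-oxocyclobut-1-en-1-yl trifluoromethanesulfonate (racemic)
Conditions: Tf2O, pyridine, CH2Cl2, −78 → −20 °C
Reagents that add atoms: trifluoromethanesulfonic anhydride (Tf2O), O=S(=O)(OS(=O)(=O)C(F)(F)F)C(F)(F)F
Why: O-Sulfonylation of an enolised cyclic 1,3-diketone, as routinely done with cyclohexane-1,3-diones; both tautomers of 7 give the same racemic triflate, whose C4 stereocentre is now fixed because its enolisation would create a cyclobutadiene.

Step 5
Reactants: 8 2,4-di-Ar-3-oxocyclobut-1-en-1-yl trifluoromethanesulfonate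
Product: 9 methyl 2,4-di-Ar-3-oxocyclobut-1-ene-1-carboxylate (racemic)
Conditions: Pd(OAc)2 (5 mol %), dppp (6 mol %), CO (1 atm), MeOH (10 equiv), i-Pr2NEt, DMF, 35 °C
Reagents that add atoms: carbon monoxide, [C-]#[O+]; methanol, CO
Why: Palladium-catalysed alkoxycarbonylation of a β-(triflyloxy)enone (oxidative addition, CO insertion, methanolysis), a standard reaction of 1,3-diketone enol triflates; the low temperature keeps the 4-aryl cyclobutenone from electrocyclic ring opening and the two flanking ortho-substituted aryl groups shield the product from conjugate addition of methanol.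

Step 6
Reactants: 9 methyl 2,4-di-Ar-3-oxocyclobut-1-ene-1-carboxylate
Product: 10 methyl all-cis-2,4-di-Ar-3-oxocyclobutane-1-carboxylate (meso; H-1, H-2 and H-4 on one face)
Conditions: H2 (1 atm), Pd/C (5 mol %), EtOAc, 0 °C → rt; filtered and used at once
Reagents that add atoms: none
Why: syn-Hydrogenation of the strained, doubly activated tetrasubstituted alkene from the face opposite the aryl group on the neighbouring sp3 carbon C4 sets H-1 and H-2 cis to H-4, giving the all-cis meso keto ester under kinetic control.

Step 7
Reactants: 10 methyl all-cis-2,4-di-Ar-3-oxocyclobutane-1-carboxylate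
Product: 11 methyl 2,4-di-Ar-3-(trifluoromethanesulfonyloxy)cyclobut-2-ene-1-carboxylate (racemic; H-1 and H-4 cis)
Conditions: KN(SiMe3)2 (1.05 equiv), THF, −78 °C (10 added to the base); PhNTf2, −78 → 0 °C
Reagents that add atoms: N-phenylbis(trifluoromethanesulfonimide) (PhNTf2), O=S(=O)(N(c1ccccc1)S(=O)(=O)C(F)(F)F)C(F)(F)F
Why: Kinetic deprotonation at a benzylic α-carbon of the ketone and O-triflation of the enolate (enol triflate synthesis); the two α-hydrogens of meso 10 are enantiotopic, so either deprotonation gives the same racemic triflate, in which the two remaining ring hydrogens stay cis.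

Step 8
Reactants: 11 methyl 2,4-di-Ar-3-(trifluoromethanesulfonyloxy)cyclobut-2-ene-1-carboxylate
Product: 12 dimethyl 2,4-di-Ar-cyclobut-1-ene-1,3-dicarboxylate (racemic; H-3 and H-4 cis)
Conditions: Pd(OAc)2 (5 mol %), dppp (6 mol %), CO (1 atm), MeOH (10 equiv), i-Pr2NEt, DMF, 35 °C
Reagents that add atoms: carbon monoxide, [C-]#[O+]; methanol, CO
Why: The same palladium-catalysed alkoxycarbonylation, now of a cyclobutenyl triflate; the vinylpalladium intermediate has no β-hydride elimination open to it inside the four-membered ring, and the temperature stays well below that of conrotatory cyclobutene opening.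

Step 9
Reactants: 12 dimethyl 2,4-di-Ar-cyclobut-1-ene-1,3-dicarboxylate
Product: 13 dimethyl all-cis-2,4-di-Ar-cyclobutane-1,3-dicarboxylate (meso; four ring hydrogens on one face)
Conditions: H2 (3 atm), Pd/C (10 mol %), EtOAc, rt
Reagents that add atoms: none
Why: syn-Hydrogenation of the cyclobutene from the face that carries only H-3 and H-4, away from the cis ester and aryl groups on those carbons, sets the last two stereocentres and gives the all-cis meso diester.

Step 10
Reactants: 13 dimethyl all-cis-2,4-di-Ar-cyclobutane-1,3-dicarboxylate
Product: 15 racemic all-cis bis-lactone (syn head-to-tail cyclobutane dimer of 7-hydroxycoumarin), via tetraphenol diester 14 (not isolated)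
Conditions: HCl (1.25 M in MeOH), 45 °C; evaporation; TsOH·H2O (10 mol %), toluene, 90 °C with removal of MeOH
Reagents that add atoms: none
Why: Acid-catalysed acetal exchange removes the four MOM groups (methanol traps the formaldehyde unit as dimethoxymethane), and each ester then lactonises with the ortho hydroxyl of a cis-neighbouring aryl group (dihydrocoumarin formation by intramolecular transesterification); the two possible phenol–ester pairings are mirror images, so the racemic all-cis bis-lactone is the only outcome.

Step 11
Reactants: 15 racemic all-cis 7,7′-dihydroxy bis-lactone; 16 3-chloro-3-methylbut-1-yne (3 equiv)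
Product: 17 racemic 7,7′-bis(2-methylbut-3-yn-2-yloxy) bis-lactone
Conditions: CuCl2·2H2O (1 mol %), DBU (2.5 equiv), MeCN, 0 °C
Reagents that add atoms: none
Why: Copper-catalysed O-alkylation of phenols by a tertiary propargylic chloride (through a copper acetylide-derived electrophile) runs at 0 °C with a non-nucleophilic amidine base, conditions under which the aryl lactones and the ring stereocentres should be untouched.

Step 12
Reactants: 17 racemic 7,7′-bis(2-methylbut-3-yn-2-yloxy) bis-lactone
Product: 18 racemic target (all-cis syn head-to-tail cyclobutane dimer of seselin)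
Conditions: o-dichlorobenzene, 160 °C, argon
Reagents that add atoms: none
Why: Aromatic propargyl Claisen rearrangement to C8, the ortho carbon between the two ring oxygens (expected, as for 7-hydroxycoumarin ethers, because the meta oxygen is acylated), then enolisation, 1,5-hydrogen shift and oxa-6π electrocyclisation close each 2,2-dimethyl-2H-pyran ring; no stereocentre is touched.

Step 13
Reactants: 18 racemic target
Product: 19 target, the enantiomer given by the SMILES
Conditions: preparative supercritical-fluid chromatography on silica-bound amylose tris(3,5-dimethylphenylcarbamate), CO2/i-PrOH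
Reagents that add atoms: none
Why: Resolution of a racemate on a chiral stationary phase, chosen because the rigid C2-symmetric bis-lactone has no acidic or basic handle for salt formation and because placing it last excludes any later erosion by lactone exchange.

Compound list
1 | squaric acid (3,4-dihydroxycyclobut-3-ene-1,2-dione) | OC1=C(O)C(=O)C1=O | starting material
2 | resorcinol (benzene-1,3-diol) | Oc1cccc(O)c1 | starting material
3 | 3-(2,4-dihydroxyphenyl)-4-hydroxycyclobut-3-ene-1,2-dione (semisquaric acid) | O=C1C(=O)C(c2ccc(O)cc2O)=C1O | intermediate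
4 | 1,3-bis(2,4-dihydroxyphenyl)squaraine (neutral quinoid form) | O=C1C=CC(=C2C(=O)C(c3ccc(O)cc3O)=C2O)C(O)=C1 | intermediate
5 | 2,4-bis(2,4-dihydroxyphenyl)-3-hydroxycyclobut-2-en-1-one (C4 stereolabile) | OC1=C(c2ccc(O)cc2O)C(=O)C1c1ccc(O)cc1O | intermediate
6 | 2,4-bis[2,4-bis(methoxymethoxy)phenyl]-3-(methoxymethoxy)cyclobut-2-en-1-one (racemic) | COCOC1=C(c2ccc(OCOC)cc2OCOC)C(=O)[C@H]1c1ccc(OCOC)cc1OCOC | intermediate
7 | 2,4-bis[2,4-bis(methoxymethoxy)phenyl]-3-hydroxycyclobut-2-en-1-one (C4 stereolabile) | OC1=C(c2ccc(OCOC)cc2OCOC)C(=O)C1c1ccc(OCOC)cc1OCOC | intermediate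
8 | 2,4-bis[2,4-bis(methoxymethoxy)phenyl]-3-oxocyclobut-1-en-1-yl trifluoromethanesulfonate (racemic) | FC(F)(F)S(=O)(=O)OC1=C(c2ccc(OCOC)cc2OCOC)C(=O)[C@H]1c1ccc(OCOC)cc1OCOC | intermediate
9 | methyl 2,4-bis[2,4-bis(methoxymethoxy)phenyl]-3-oxocyclobut-1-ene-1-carboxylate (racemic) | COC(=O)C1=C(c2ccc(OCOC)cc2OCOC)C(=O)[C@H]1c1ccc(OCOC)cc1OCOC | intermediate
10 | methyl all-cis-2,4-bis[2,4-bis(methoxymethoxy)phenyl]-3-oxocyclobutane-1-carboxylate (meso) | COC(=O)[C@H]1[C@@H](c2ccc(OCOC)cc2OCOC)C(=O)[C@H]1c1ccc(OCOC)cc1OCOC | intermediate
11 | methyl 2,4-bis[2,4-bis(methoxymethoxy)phenyl]-3-(trifluoromethanesulfonyloxy)cyclobut-2-ene-1-carboxylate (racemic; H-1 and H-4 cis) | COC(=O)[C@H]1[C@@H](c2ccc(OCOC)cc2OCOC)C(OS(=O)(=O)C(F)(F)F)=C1c1ccc(OCOC)cc1OCOC | intermediate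
12 | dimethyl 2,4-bis[2,4-bis(methoxymethoxy)phenyl]cyclobut-1-ene-1,3-dicarboxylate (racemic; H-3 and H-4 cis) | COC(=O)[C@H]1[C@@H](c2ccc(OCOC)cc2OCOC)C(C(=O)OC)=C1c1ccc(OCOC)cc1OCOC | intermediate
13 | dimethyl all-cis-2,4-bis[2,4-bis(methoxymethoxy)phenyl]cyclobutane-1,3-dicarboxylate (meso) | COC(=O)[C@H]1[C@@H](c2ccc(OCOC)cc2OCOC)[C@@H](C(=O)OC)[C@H]1c1ccc(OCOC)cc1OCOC | intermediate
14 | dimethyl all-cis-2,4-bis(2,4-dihydroxyphenyl)cyclobutane-1,3-dicarboxylate (meso) | COC(=O)[C@H]1[C@@H](c2ccc(O)cc2O)[C@@H](C(=O)OC)[C@H]1c1ccc(O)cc1O | intermediate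
15 | racemic all-cis bis-lactone, the syn head-to-tail cyclobutane dimer of 7-hydroxycoumarin (four ring hydrogens cis; 7,7′-dihydroxy) | Oc1ccc2c(c1)OC(=O)[C@H]3[C@@H]2[C@H]4C(=O)Oc5cc(O)ccc5[C@H]43 | intermediate
16 | 3-chloro-3-methylbut-1-yne | CC(C)(Cl)C#C | starting material
17 | racemic 7,7′-bis(2-methylbut-3-yn-2-yloxy) derivative of 15 | C#CC(C)(C)Oc1ccc2c(c1)OC(=O)[C@H]3[C@@H]2[C@H]4C(=O)Oc5cc(OC(C)(C)C#C)ccc5[C@H]43 | intermediate
18 | racemic target (all-cis syn head-to-tail cyclobutane dimer of seselin) | CC1(C)C=Cc2c(ccc3c2OC(=O)[C@H]2[C@@H]3[C@H]3C(=O)Oc4c5c(ccc4[C@H]32)OC(C)(C)C=C5)O1 | intermediate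
19 | CNP0167575.1, single enantiomer as given | CC1(C)C=Cc2c(ccc3c2OC(=O)[C@H]2[C@@H]3[C@H]3C(=O)Oc4c5c(ccc4[C@H]32)OC(C)(C)C=C5)O1 | target

Total step count: 13. Longest linear sequence: 13 (the route is fully linear from 1 and 2).

Steps most likely to fail

Step 2. Hydrogen may be taken up at the wrong site or in excess, and the unprotected leuco compound may re-oxidise to the dye or decompose before it is protected. The fallback sets out from 4 and returns at 5. Benzenethiol (DMF, rt) is added to the electrophilic ring carbon of the dye, the known mode of thiol addition to squaraines, to give 2,4-bis(2,4-dihydroxyphenyl)-3-hydroxy-4-(phenylsulfanyl)cyclobut-2-en-1-one F1. The tertiary α-keto C–S bond is then cleaved reductively (Zn, AcOH, rt) to give 5.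

Step 9. Hydrogen delivery to the crowded tetrasubstituted cyclobutene may be slow or poorly face-selective, with double-bond migration or conrotatory ring opening competing. The fallback sets out from 12 and returns at 15. The MOM groups are removed and the lactones closed first (conditions of step 10), giving the cyclobutene-fused coumarin/dihydrocoumarin bis-lactone F2 or its lactone-pairing isomer F3; both are racemic and converge. In these both lactone rings tilt to one face of the cyclobutene. The lactone-conjugated alkene is then reduced from the open convex face by copper hydride conjugate reduction (Cu(OAc)2, 1,2-bis(diphenylphosphino)benzene, polymethylhydrosiloxane, t-BuOH, toluene) or by hydrogenation. Protonation of the lactone enolate can only give the cis-fused ring, so 15 results.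

Step 12. Rearrangement may go to the less hindered ortho carbon C6 and give the linear pyran, or the strained cyclobutane may open at the reaction temperature. The fallback sets out from 15 and returns at 18. C6 and C6′ are blocked by bromination (N-bromosuccinimide, MeCN, 0 °C, the less hindered ortho position of each phenol) to give the 6,6′-dibromo bis-lactone F4. The conditions of steps 11 and 12 then lead through the 6,6′-dibromo bis(propargyl ether) F5 to the 6,6′-dibromo bis-pyran F6, in which rearrangement can only have gone to C8. Radical hydrodebromination (Bu3SnH, AIBN, benzene, 80 °C) returns to 18.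

Further compounds
F1 | step 2 | 2,4-bis(2,4-dihydroxyphenyl)-3-hydroxy-4-(phenylsulfanyl)cyclobut-2-en-1-one (racemic) | OC1=C(c2ccc(O)cc2O)C(=O)C1(Sc1ccccc1)c1ccc(O)cc1O
F2 | step 9 | racemic cyclobutene-fused bis-lactone, 7,7′-dihydroxy, C3′=C4′ unsaturated (coumarin on one side, cis-fused dihydrocoumarin on the other) | Oc1ccc2c(c1)OC(=O)[C@H]3[C@@H]2C4=C3c5ccc(O)cc5OC4=O
F3 | step 9 | racemic lactone-pairing isomer of F2 (each lactone spans one sp3 and one sp2 ring carbon; the two ring hydrogens cis) | Oc1ccc2c(c1)OC(=O)C3=C4c5ccc(O)cc5OC(=O)[C@H]4[C@@H]23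
F4 | step 12 | racemic 6,6′-dibromo derivative of 15 | Oc1c(Br)cc2c(c1)OC(=O)[C@H]3[C@@H]2[C@H]4C(=O)Oc5cc(O)c(Br)cc5[C@H]43
F5 | step 12 | racemic 6,6′-dibromo-7,7′-bis(2-methylbut-3-yn-2-yloxy) bis-lactone | C#CC(C)(C)Oc1c(Br)cc2c(c1)OC(=O)[C@H]3[C@@H]2[C@H]4C(=O)Oc5cc(OC(C)(C)C#C)c(Br)cc5[C@H]43
F6 | step 12 | racemic 6,6′-dibromo derivative of 18 | CC1(C)C=Cc2c(c(Br)cc3c2OC(=O)[C@H]2[C@@H]3[C@H]3C(=O)Oc4c5c(c(Br)cc4[C@H]32)OC(C)(C)C=C5)O1
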